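The earlier runs and the new flask were generated by integration for an exercise, and the scatter is random.

I counted the ligand first.

| setting | west | east | south | theta | eta | alpha |
|---|---|---|---|---|---|---|
| starting complex | 0.050 M | 0.050 M | 0.050 M | 0.050 M | 0.050 M | 0.050 M |
| incoming ligand | 0.032 M | 0.073 M | 0.23 M | 0.0250 M | 0.0600 M | 0.200 M |
| remark | run made earlier | run made earlier | run made earlier |  |  |  |
| time |  |  |  | 4.0 h | 4.0 h | 4.0 h |

| run | time / h | complex with one exchanged / % | complex with three exchanged / % | starting complex / % |
|---|---|---|---|---|
| west | 0.250 | 6 | 1 | 91 |
| west | 0.417 | 10 | 0 | 87 |
| west | 0.833 | 13 | 1 | 81 |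
| west | 1.33 | 18 | 2 | 71 |
| west | 3.00 | 20 | 1 | 64 |
| east | 0.500 | 23 | 1 | 72 |
| east | 1.00 | 23 | 0 | 58 |
| east | 1.50 | 21 | 0 | 46 |
| east | 2.50 | 20 | 0 | 41 |
| east | 3.00 | 20 | 2 | 36 |
| south | 0.250 | 21 | 4 | 54 |
| south | 0.667 | 26 | 7 | 24 |
| south | 1.33 | 13 | 6 | 11 |
| south | 2.00 | 7 | 0 | 8 |
| south | 3.00 | 3 | 1 | 2 |

(each reading ± 2 percentage points)

- on the list of suspects stand: starting complex + incoming ligand <-> leaving ligand + complex with one exchanged; complex with two exchanged -> side product; complex with one exchanged + incoming ligand <-> leaving ligand + complex with two exchanged; complex with two exchanged + incoming ligand <-> leaving ligand + complex with three exchanged; complex with three exchanged + incoming ligand <-> leaving ligand + complex with four exchanged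

- complex with one exchanged at the end, in percent of the starting complex charged, for each flask in turn (theta, eta, alpha)

How far could each charge go? On the suspected path a starting complex takes two exchanges before side product forms, so each complex that ends as side product costs two incoming ligands. I therefore divided [incoming ligand] charged by twice [starting complex] charged and called the result the reach 25.0% for theta, 60.0% for eta and 200% for alpha. The reach, the share of the complex charged that the ligand can pay to take to side product, names the limiting reagent. It is the incoming ligand in theta and eta, and the starting complex in alpha.

Did the earlier runs respect that count? In the west run, with a reach of 32.0%, the readings at 3.00 h, taken at one ligand for each complex with one exchanged and two for the rest of what had left the starting complex, put the ligand spent near 52.0% of the complex charged, against 64.0% supplied, and starting complex still read 64%.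

What does the reach mean for complex with one exchanged? At 3.00 h it read 20% in west and 20% in east, whose reach was 73.0%, beside 64% and 36% of starting complex. In south, with a reach of 230%, it read 3% at 3.00 h, beside 2% of starting complex. So I placed theta and eta with west and east, and alpha with south.

The forecast gave 19%, 20% and 2.5%, and for alpha it spoke of ligand “with an excess remaining”.

The flasks gave 17.6%, 17.5% and 2.15%, within the margin.

    starting complex + incoming ligand ⇌ leaving ligand + complex with one exchanged (K = 2.90, k = 0.190 /M/min)
    complex with two exchanged → side product (k = 0.100 /min)
    complex with one exchanged + incoming ligand ⇌ leaving ligand + complex with two exchanged (K = 0.430, k = 0.570 /M/min)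
    complex with two exchanged + incoming ligand ⇌ leaving ligand + complex with three exchanged (K = 0.350, k = 0.320 /M/min)
    complex with three exchanged + incoming ligand ⇌ leaving ligand + complex with four exchanged (K = 0.310, k = 0.0440 /M/min)

In theta at 4.00 h, complex with one exchanged was being made at 0.562 of the rate at which it was used up, each step taken net, and at 40.0 h it stood at 4.80%, with side product at 22.1%, under the reach of 25.0%. In alpha, with a reach of 200%, side product stood at 100% at 40.0 h, and the incoming ligand left was 50.0% of its charge, the 50.0% that this reach leaves over.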